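**Plan**

- The retrosynthesis first cuts the depside ester bond (ring A carbonyl to O4 of ring B), then the three O–CH3 bonds and the benzyl ester, so that both rings fall back on one resorcylate, benzyl 2,4-dihydroxy-6-pentylbenzoate 7.
- Ring B of 7 is cut at C3–C4, which unmasks its isomer, pyranone 4. Pyranone 4 is cut at the lactone O1–C2 bond and at the C4–C5 bond (acetoacetate carbon to ynoate β-carbon).
- Enabling feature: ring B (the 2-methoxy-6-pentylbenzoic acid ring with the ester oxygen on C4) has, as its 2,4-dihydroxy benzyl ester, the same atoms as benzyl 6-methyl-2-oxo-4-pentyl-2H-pyran-5-carboxylate. The 6-methyl carbon is ring B C3, the lactone carbonyl is C4, and the pentyl, ester and ring-oxygen carbons already sit where C6, C1 and C2 will be.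
- Forward order: the pyranone ring is made first (Michael addition, enol lactonisation), then the benzene ring from it (alkoxide opening, Claisen closure). One portion of 7 becomes the ring A acid (dimethylation, hydrogenolysis) and acylates O4 of a second portion; O2-methylation and hydrogenolysis finish the route.
- Stereochemistry: the target has no stereocentre. The one geometric demand, a cis dienoate in the ring-opened intermediate, is inherited from the lactone.

Key step: step 2

Assumption: pyranone 4 is numbered from the ring oxygen with the lactone carbonyl as C2, and the 1 M solution of sodium benzyloxide (NaOBn) in BnOH is taken as a commercial reagent.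

**Route**

Step 1
Reactants: 1 methyl oct-2-ynoate; 2 benzyl acetoacetate
Product: 4 benzyl 6-methyl-2-oxo-4-pentyl-2H-pyran-5-carboxylate, via 5-benzyl 1-methyl (Z)-4-acetyl-3-pentylpent-2-enedioate 3 (not isolated)
Conditions: NaH (0.15 equiv), THF, 0 °C to 50 °C, 2 in slight excess; then AcOH quench, cat. TsOH, toluene, 80 °C (MeOH distilled off)
Reagents that add atoms: none
Why: Base-catalysed Michael addition of the acetoacetate enolate through carbon to the β-carbon of the ynoate (anti addition, which places the new carbon cis to the methyl ester) gives 3, whose enol oxygen closes onto that methyl ester (6-exo-trig enol lactonisation) with loss of methanol, the acid finish closing whatever adduct the catalytic base holds back as its stabilised enolate; this is the classical β-keto ester plus alkynoate route to 6-methyl-2-pyranone-5-carboxylates, and the benzyl ester should survive because the released methanol is hardly deprotonated by the stabilised enolates and is removed in the acid phase.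

Step 2
Reactants: 4 benzyl 6-methyl-2-oxo-4-pentyl-2H-pyran-5-carboxylate
Product: 7 benzyl 2,4-dihydroxy-6-pentylbenzoate, via dibenzyl (Z)-4-acetyl-3-pentylpent-2-enedioate 5 (not isolated), via benzyl 2,4-dioxo-6-pentylcyclohex-5-ene-1-carboxylate 6 (not isolated)
Conditions: NaOBn (3 equiv, 1 M in BnOH), 80 °C, Ar; then 1 M aq. HCl, 0 °C
Reagents that add atoms: none
Why: Benzyloxide attacks C2 of pyranone 4, the C2–O1 bond breaks and the ring unfolds into the sodium enolate of keto diester 5, in which the double bond keeps the cis arrangement it had in the lactone, so the acetyl group and the newly formed benzyl ester remain neighbours; the small equilibrium share of the enolate on the acetyl methyl carbon then adds to that ester carbonyl, benzyloxide is expelled, and dione 6 enolises twice to the resorcinol, isolated after acidification. The closest known reaction type is the sodium alkoxide isomerisation of 6-methyl-2-pyranone-5-carboxylic esters to 2,4-dihydroxybenzoates, which is the second half of the Michael–Claisen resorcylate synthesis from acetoacetates and alkynoates. Ring B closes in the 6-exo-trig mode (Dieckmann-type Claisen condensation), the new bond joining the former methyl carbon (ring B C3) to the former lactone carbonyl (ring B C4). No stereocentre is formed. The selectivity required is C-acylation by the methyl carbon over return of the enol oxygen to the lactone; it is secured because relactonisation is reversible whereas the Claisen product leaves the equilibrium as an aromatic phenoxide, which is why three equivalents of base are used. Benzyloxide as the alkoxide makes every ester exchange degenerate, and the product emerges with its two hydroxyls already differentiated, the 2-hydroxyl being hydrogen-bonded to the ester.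

Step 3
Reactants: 7 benzyl 2,4-dihydroxy-6-pentylbenzoate (one portion)
Product: 8 benzyl 2,4-dimethoxy-6-pentylbenzoate
Conditions: MeI (excess), K2CO3, DMF, 50 °C
Reagents that add atoms: iodomethane, CI
Why: Williamson O-methylation of both phenoxides; the hydrogen-bonded 2-hydroxyl reacts more slowly but should yield to excess iodomethane in warm DMF, while the hindered benzyl ester is inert to carbonate.

Step 4
Reactants: 8 benzyl 2,4-dimethoxy-6-pentylbenzoate
Product: 9 2,4-dimethoxy-6-pentylbenzoic acid
Conditions: H2 (1 atm), 10% Pd/C, EtOAc, rt
Reagents that add atoms: none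
Why: Catalytic hydrogenolysis cleaves the benzylic C–O bond under neutral conditions, which avoids the sluggish saponification of a 2,6-disubstituted benzoate and leaves the aryl methyl ethers untouched.

Step 5
Reactants: 9 2,4-dimethoxy-6-pentylbenzoic acid; 7 benzyl 2,4-dihydroxy-6-pentylbenzoate (second portion)
Product: 11 benzyl 4-[(2,4-dimethoxy-6-pentylbenzoyl)oxy]-2-hydroxy-6-pentylbenzoate, via 2,4-dimethoxy-6-pentylbenzoic trifluoroacetic anhydride 10 (not isolated)
Conditions: TFAA, toluene, rt (9 and TFAA premixed, then 7)
Reagents that add atoms: none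
Why: Esterification through the mixed trifluoroacetic anhydride is a standard depside coupling for hindered, electron-rich benzoic acids, and the free 4-hydroxyl of 7 should be acylated in preference to the 2-hydroxyl, which is tied up in a hydrogen bond to the ester carbonyl and flanked by the ester.

Step 6
Reactants: 11 benzyl 4-[(2,4-dimethoxy-6-pentylbenzoyl)oxy]-2-hydroxy-6-pentylbenzoate
Product: 12 benzyl 4-[(2,4-dimethoxy-6-pentylbenzoyl)oxy]-2-methoxy-6-pentylbenzoate
Conditions: MeI, K2CO3, acetone, reflux
Reagents that add atoms: iodomethane, CI
Why: Williamson methylation of the remaining chelated phenol; anhydrous carbonate in acetone supplies no nucleophile for the depside ester, whose carbonyl is shielded by the 2-methoxy and 6-pentyl groups of ring A.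

Step 7
Reactants: 12 benzyl 4-[(2,4-dimethoxy-6-pentylbenzoyl)oxy]-2-methoxy-6-pentylbenzoate
Product: 13 planaic acid, 4-[(2,4-dimethoxy-6-pentylbenzoyl)oxy]-2-methoxy-6-pentylbenzoic acid
Conditions: H2 (1 atm), 10% Pd/C, EtOAc, rt
Reagents that add atoms: none
Why: Hydrogenolysis removes the benzyl ester selectively, because the aryl ester of the depside has no benzylic C–O bond and is not reduced under these conditions.

**Compound list**

1 | methyl oct-2-ynoate | CCCCCC#CC(=O)OC | starting material
2 | benzyl acetoacetate (benzyl 3-oxobutanoate) | CC(=O)CC(=O)OCc1ccccc1 | starting material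
3 | 5-benzyl 1-methyl (Z)-4-acetyl-3-pentylpent-2-enedioate (racemic and labile at C4) | CCCCC/C(=C/C(=O)OC)C(C(C)=O)C(=O)OCc1ccccc1 | intermediate (not isolated)
4 | benzyl 6-methyl-2-oxo-4-pentyl-2H-pyran-5-carboxylate | CCCCCC1=CC(=O)OC(C)=C1C(=O)OCc1ccccc1 | intermediate
5 | dibenzyl (Z)-4-acetyl-3-pentylpent-2-enedioate (racemic and labile at C4; present as its sodium enolate) | CCCCC/C(=C/C(=O)OCc1ccccc1)C(C(C)=O)C(=O)OCc1ccccc1 | intermediate (not isolated)
6 | benzyl 2,4-dioxo-6-pentylcyclohex-5-ene-1-carboxylate (dione tautomer of 7) | CCCCCC1=CC(=O)CC(=O)C1C(=O)OCc1ccccc1 | intermediate (not isolated)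
7 | benzyl 2,4-dihydroxy-6-pentylbenzoate | CCCCCc1cc(O)cc(O)c1C(=O)OCc1ccccc1 | intermediate
8 | benzyl 2,4-dimethoxy-6-pentylbenzoate | CCCCCc1cc(OC)cc(OC)c1C(=O)OCc1ccccc1 | intermediate
9 | 2,4-dimethoxy-6-pentylbenzoic acid | CCCCCc1cc(OC)cc(OC)c1C(=O)O | intermediate
10 | 2,4-dimethoxy-6-pentylbenzoic trifluoroacetic anhydride | CCCCCc1cc(OC)cc(OC)c1C(=O)OC(=O)C(F)(F)F | intermediate (not isolated)
11 | benzyl 4-[(2,4-dimethoxy-6-pentylbenzoyl)oxy]-2-hydroxy-6-pentylbenzoate | CCCCCc1cc(OC(=O)c2c(CCCCC)cc(OC)cc2OC)cc(O)c1C(=O)OCc1ccccc1 | intermediate
12 | benzyl 4-[(2,4-dimethoxy-6-pentylbenzoyl)oxy]-2-methoxy-6-pentylbenzoate | CCCCCc1cc(OC(=O)c2c(CCCCC)cc(OC)cc2OC)cc(OC)c1C(=O)OCc1ccccc1 | intermediate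
13 | planaic acid | CCCCCc1cc(OC(=O)c2c(CCCCC)cc(OC)cc2OC)cc(OC)c1C(=O)O | target

**Step count and risks**

Total step count: 7.
Longest linear sequence: 7 steps (steps 1–2 to resorcylate 7, steps 3–4 to the ring A acid 9, steps 5–7 to the target). The ring B portion of 7 enters at step 5 after 2 steps.

Steps most likely to fail:

1. Step 2. The ring-opened enolate may simply persist, because its negative charge is already spread over three carbonyl groups and the methyl ketone is deprotonated only to a small extent. Benzyloxide or traces of hydroxide may also divert material by conjugate attack, hydrolysis and decarboxylation. The fallback forms the same C3–C4 Claisen bond one oxidation level lower and aromatises afterwards; it sets out from 1 and 2 and returns at 7. Semihydrogenation of 1 (H2, Pd/CaCO3 poisoned with Pb(OAc)2, quinoline, EtOAc) would give methyl (Z)-oct-2-enoate F1. Treating 2 and F1 with NaOBn (1 equiv) in BnOH at 80 °C should run the classical Michael–Dieckmann sequence through 1-benzyl 5-methyl 2-acetyl-3-pentylpentanedioate F2 (not isolated) to benzyl 2-hydroxy-4-oxo-6-pentylcyclohex-2-ene-1-carboxylate F3, a stereoisomer mixture whose centres vanish on aromatisation. Exchange of the methyl ester for benzyl in this medium would alter only which alcohol is expelled in the ring closure. Bromination with Br2 (1 equiv) in DMF at 0 °C to benzyl 3-bromo-2-hydroxy-4-oxo-6-pentylcyclohex-2-ene-1-carboxylate F4, followed by loss of hydrogen bromide on warming to 80 °C, would then deliver 7.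

2. Step 1. The ambident acetoacetate enolate may add through oxygen, the ynoate may isomerise or oligomerise under base, the catalytic cycle may stall once the base is sequestered as the stabilised adduct enolate, and the released methanol may exchange with the benzyl ester. The fallback builds the pyranone ring first and attaches the pentyl group by cross-coupling; it sets out from 2 and returns at 4. Compound 2 with malonyl dichloride in refluxing 1,2-dichloroethane should give benzyl 4-hydroxy-6-methyl-2-oxo-2H-pyran-5-carboxylate F5. Tf2O and Et3N in CH2Cl2 at −78 °C would convert it into benzyl 6-methyl-2-oxo-4-(trifluoromethylsulfonyloxy)-2H-pyran-5-carboxylate F6. Negishi coupling of F6 with n-pentylzinc bromide and PdCl2(dppf) in THF at rt would give 4.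

3. Step 6. Methylation of the hydrogen-bonded phenol is slow, which gives carbonate-mediated cleavage of the depside ester time to compete. The fallback installs the 2-methoxy group before the rings are joined; it sets out from 7 and returns at 12, bypassing 11. Selective protection of the unchelated 4-hydroxyl (MOMCl, i-Pr2NEt, CH2Cl2, 0 °C) would give benzyl 2-hydroxy-4-(methoxymethoxy)-6-pentylbenzoate F7. Methylation (MeI, K2CO3, DMF, 50 °C) would give benzyl 2-methoxy-4-(methoxymethoxy)-6-pentylbenzoate F8, and acetal cleavage (cat. HCl, MeOH/THF, 40 °C) would give benzyl 4-hydroxy-2-methoxy-6-pentylbenzoate F9. Coupling of F9 with acid 9 through mixed anhydride 10 (TFAA, toluene, rt) would then give 12 directly.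

**Further compounds**

F1 | step 2 | methyl (Z)-oct-2-enoate | CCCCC/C=C\C(=O)OC
F2 | step 2 | 1-benzyl 5-methyl 2-acetyl-3-pentylpentanedioate | CCCCCC(CC(=O)OC)C(C(C)=O)C(=O)OCc1ccccc1
F3 | step 2 | benzyl 2-hydroxy-4-oxo-6-pentylcyclohex-2-ene-1-carboxylate | CCCCCC1CC(=O)C=C(O)C1C(=O)OCc1ccccc1
F4 | step 2 | benzyl 3-bromo-2-hydroxy-4-oxo-6-pentylcyclohex-2-ene-1-carboxylate | CCCCCC1CC(=O)C(Br)=C(O)C1C(=O)OCc1ccccc1
F5 | step 1 | benzyl 4-hydroxy-6-methyl-2-oxo-2H-pyran-5-carboxylate | CC1=C(C(=O)OCc2ccccc2)C(O)=CC(=O)O1
F6 | step 1 | benzyl 6-methyl-2-oxo-4-(trifluoromethylsulfonyloxy)-2H-pyran-5-carboxylate | CC1=C(C(=O)OCc2ccccc2)C(OS(=O)(=O)C(F)(F)F)=CC(=O)O1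
F7 | step 6 | benzyl 2-hydroxy-4-(methoxymethoxy)-6-pentylbenzoate | CCCCCc1cc(OCOC)cc(O)c1C(=O)OCc1ccccc1
F8 | step 6 | benzyl 2-methoxy-4-(methoxymethoxy)-6-pentylbenzoate | CCCCCc1cc(OCOC)cc(OC)c1C(=O)OCc1ccccc1
F9 | step 6 | benzyl 4-hydroxy-2-methoxy-6-pentylbenzoate | CCCCCc1cc(O)cc(OC)c1C(=O)OCc1ccccc1
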